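**Plan**

1. Locants (longipinane type): C1 ketone, C2 CH2, C3 CH(CH3), cyclobutane C4–C5–C11–C10 (C4 next to C3, C11 next to C1, C10 carries CH3), C6 C(CH3)2, C7 and C9 the two ester carbinols, C8 the CH2 between them.
2. Retrosynthesis: cut the two angelate C–O bonds; then C6–C7 and C8–C9 together, which removes the C7–C8 unit as a ketene and leaves a bicyclo[2.1.1]hexan-2-one with C9 bonded directly to C6; then C5–C6 (carbenoid C–H insertion); then C4–C5 with C10–C11 (intramolecular ketene–alkene [2+2]); then C4=C10 (Wittig) and C2–C3 (auxiliary-controlled alkylation).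
3. Enabling feature: C7 and C9 are oxygenated and flank the C8 methylene inside the seven-membered ring, so that ring is a masked cycloheptane-1,3-dione; because C5 and C10 are 1,3 and cis on the cyclobutane, C6 and C9 can first be tied by a temporary bond as a cyclopentanone, whose silyl enol ether takes up dichloroketene and is then cleaved again at C6–C9.
4. Forward order: acyclic chain; cyclobutane plus six-membered ring in one [2+2]; temporary five-membered ring; seven-membered ring by two-carbon ring expansion; C6 methyls; diol; C1 ketone (unmasked from C=CH2); esters.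
5. Stereochemistry: C3 from the oxazolidinone auxiliary; C4, C10, C11 from the [2+2] (alkene geometry and the C3 methyl); C5 from the retentive C–H insertion; C7 and C9 from the CBS catalyst.

Key step: step 13

Remark: where a step creates a centre that is planarised again later (C6 and C9 in 24 and 25, C6 in 27, the spiro carbon of 32), both epimers are carried on and the SMILES leave that centre undefined.

**Route**

Step 1
Reactants: 1 (S)-4-benzyl-3-propanoyl-1,3-oxazolidin-2-one; 2 ethyl (E)-4-bromo-3-methylbut-2-enoate
Product: 3 ethyl (2E,5R)-6-[(4S)-4-benzyl-2-oxo-1,3-oxazolidin-3-yl]-3,5-dimethyl-6-oxohex-2-enoate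
Conditions: NaN(SiMe3)2, THF, −78 °C; then 2, −78 to −40 °C
Reagents that add atoms: none
Why: Evans asymmetric alkylation, in which the chelated Z-sodium enolate is alkylated by the allylic bromide on the face opposite the benzyl group, setting the future C3 stereocentre as R, while the β,β-disubstituted enoate is a poor Michael acceptor so that SN2 displacement should prevail.

Step 2
Reactants: 3 ethyl (2E,5R)-6-[(4S)-4-benzyl-2-oxo-1,3-oxazolidin-3-yl]-3,5-dimethyl-6-oxohex-2-enoate
Product: 4 ethyl (2E,5R)-6-hydroxy-3,5-dimethylhex-2-enoate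
Conditions: NaBH4, THF–H2O, 0 °C to rt
Reagents that add atoms: none
Why: Reductive cleavage of the N-acyl oxazolidinone by borohydride, which attacks the activated imide carbonyl and should leave the conjugated ester and the stereocentre untouched.

Step 3
Reactants: 4 ethyl (2E,5R)-6-hydroxy-3,5-dimethylhex-2-enoate
Product: 5 ethyl (2E,5R)-3,5-dimethyl-6-oxohex-2-enoate
Conditions: Dess–Martin periodinane, pyridine, CH2Cl2, 0 °C to rt
Reagents that add atoms: none
Why: Dess–Martin oxidation of a primary alcohol under buffered, non-basic conditions that should not epimerise the α-methyl aldehyde.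

Step 4
Reactants: 5 ethyl (2E,5R)-3,5-dimethyl-6-oxohex-2-enoate; 6 2-(triphenylphosphoranylidene)propanal
Product: 7 ethyl (2E,5R,6E)-3,5,7-trimethyl-8-oxoocta-2,6-dienoate
Conditions: toluene, 80 °C
Reagents that add atoms: none
Why: Wittig olefination with a stabilised formyl ylide, which should give the E trisubstituted enal, the geometry that later fixes the configuration of the quaternary carbon C10.

Step 5
Reactants: 7 ethyl (2E,5R,6E)-3,5,7-trimethyl-8-oxoocta-2,6-dienoate
Product: 9 (2E,5R,6E)-8-hydroxy-3,5,7-trimethylocta-2,6-dienoic acid, via hydroxy ester 8 (not isolated)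
Conditions: NaBH4, EtOH, 0 °C; then LiOH, H2O, rt; HCl work-up
Reagents that add atoms: lithium hydroxide, [Li+].[OH-]
Why: Chemoselective 1,2-reduction of the aldehyde by borohydride followed in the same flask by saponification of the ethyl ester, neither of which touches the stereocentre.

Step 6
Reactants: 9 (2E,5R,6E)-8-hydroxy-3,5,7-trimethylocta-2,6-dienoic acid
Product: 11 (2E,5R,6E)-8-acetoxy-3,5,7-trimethylocta-2,6-dienoic acid, via mixed anhydride 10 (not isolated)
Conditions: Ac2O, pyridine, DMAP (cat.), CH2Cl2, rt; aqueous work-up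
Reagents that add atoms: acetic anhydride, CC(=O)OC(C)=O
Why: DMAP-catalysed acetylation of the allylic alcohol, in which the carboxyl group is acetylated as well and that mixed anhydride is hydrolysed selectively on aqueous work-up.

Step 7
Reactants: 11 (2E,5R,6E)-8-acetoxy-3,5,7-trimethylocta-2,6-dienoic acid
Product: 14 [(1S,4R,5R,7R)-4,7-dimethyl-2-methylidene-6-oxobicyclo[3.1.1]heptan-7-yl]methyl acetate, via acid chloride 12 (not isolated), via vinylketene 13 (not isolated)
Conditions: (COCl)2, DMF (cat.), CH2Cl2, rt; evaporate; then slow addition to Et3N, toluene, reflux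
Reagents that add atoms: none
Why: Intramolecular vinylketene–alkene [2+2] cycloaddition, in which 1,4-dehydrochlorination through the methyl group cis to the acyl chloride gives the vinylketene, its carbonyl carbon (C5) bonds to the internal alkene carbon C4 and its α-carbon (C11) to the more substituted terminus C10 (the bridged mode expected for a trisubstituted alkene), the E geometry places the C10 methyl syn to the three-carbon bridge, and the C3 methyl should sit pseudo-equatorial and away from the cis alkene methyl (allylic 1,3-strain), thereby selecting the alkene face that sets C4, C10 and C11.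

Step 8
Reactants: 14 [(1S,4R,5R,7R)-4,7-dimethyl-2-methylidene-6-oxobicyclo[3.1.1]heptan-7-yl]methyl acetate
Product: 16 [(1S,4R,5R,7R)-4,7-dimethyl-2-methylidenebicyclo[3.1.1]heptan-7-yl]methanol, via hydrazone 15 (not isolated)
Conditions: N2H4·H2O, KOH, diethylene glycol, 130 °C then 200 °C
Reagents that add atoms: none
Why: Wolff–Kishner reduction (Huang-Minlon procedure) of the non-enolisable cyclobutanone to CH2 with concurrent cleavage of the acetate, conditions that an exocyclic methylene on this ring system should tolerate.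

Step 9
Reactants: 16 [(1S,4R,5R,7R)-4,7-dimethyl-2-methylidenebicyclo[3.1.1]heptan-7-yl]methanol
Product: 18 (1S,4R,5R,7R)-4,7-dimethyl-2-methylidenebicyclo[3.1.1]heptane-7-carboxylic acid, via aldehyde 17 (not isolated)
Conditions: TEMPO (cat.), PhI(OAc)2, MeCN–H2O, rt
Reagents that add atoms: water, O
Why: Oxoammonium (TEMPO) oxidation of the primary alcohol through the aldehyde hydrate to the acid, which is selective for the alcohol over the 1,1-disubstituted alkene.

Step 10
Reactants: 18 (1S,4R,5R,7R)-4,7-dimethyl-2-methylidenebicyclo[3.1.1]heptane-7-carboxylic acid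
Product: 20 2-diazo-1-[(1S,4R,5R,7R)-4,7-dimethyl-2-methylidenebicyclo[3.1.1]heptan-7-yl]ethan-1-one, via acid chloride 19 (not isolated)
Conditions: (COCl)2, DMF (cat.), CH2Cl2, 0 °C to rt; evaporate; then Me3SiCHN2, MeCN–THF, 0 °C
Reagents that add atoms: (trimethylsilyl)diazomethane, C[Si](C)(C)C=[N+]=[N-]
Why: Acylation of trimethylsilyldiazomethane by the acid chloride (first stage of the Arndt–Eistert sequence) with loss of Me3SiCl, helped by the quaternary α-carbon, which rules out ketene formation from the chloride.

Step 11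
Reactants: 20 2-diazo-1-[(1S,4R,5R,7R)-4,7-dimethyl-2-methylidenebicyclo[3.1.1]heptan-7-yl]ethan-1-one
Product: 21 5,7-dimethyl-3-methylidenetricyclo[4.3.0.0(2,7)]nonan-8-one (target cyclobutane with the C9 carbonyl bonded directly to C6H2 and C1 as C=CH2)
Conditions: Rh2(OAc)4 (cat.), CH2Cl2, rt, slow addition
Reagents that add atoms: none
Why: Dirhodium carbenoid C–H insertion forming a cyclopentanone (1,5-insertion), in which the acyl group on C10 and the C5 hydrogen anti to the three-carbon bridge are held parallel on the same face of the cyclobutane, insertion proceeds with retention and so sets C5 with C6 cis to C9, and the exocyclic alkene on the opposite face is out of reach for cyclopropanation.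

Step 12
Reactants: 21 5,7-dimethyl-3-methylidenetricyclo[4.3.0.0(2,7)]nonan-8-one
Product: 22 trimethylsilyl enol ether of 21 (C9–OSiMe3 with a C9=C6 double bond)
Conditions: LiN(iPr)2, Me3SiCl, THF, −78 °C
Reagents that add atoms: chlorotrimethylsilane, C[Si](C)(C)Cl
Why: Kinetic enolisation with internal silyl quench, which should give a single regioisomer because C6 is the only enolisable position (C10 is quaternary).

Step 13
Reactants: 22 trimethylsilyl enol ether of 21; 23 dichloroacetyl chloride
Product: 24 dichlorocyclobutanone adduct (four-membered ring C6–C7(=O)–C8Cl2–C9(OSiMe3) cis-fused across the former C6=C9 bond; both face isomers)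
Conditions: Et3N, hexane, 0 °C to rt, slow addition of 23
Reagents that add atoms: none
Why: Triethylamine dehydrochlorinates 23 to dichloroketene, whose electrophilic sp carbon (future C7) is attacked by the nucleophilic enol carbon C6 while the CCl2 terminus (future C8) closes onto the silyloxy carbon C9, so C6–C7 and C8–C9 form in one asynchronous event; the closest known reaction is the dichloroketene–trimethylsilyl enol ether cycloaddition used for the two-carbon expansion of cyclopentanone to cycloheptane-1,3-dione. The only ring closed is the cyclobutanone C6–C7–C8–C9, formed in a formal thermal [2+2] mode (orthogonal ketene approach, zwitterion-like transition state collapsing by four-membered ring closure) onto the strained C6=C9 bond of the bicyclo[2.1.1]hexene, and release of that olefin strain should accelerate it. The two new stereocentres C6 and C9 are necessarily cis because both bonds form on one face of the enol ether, and which face is used (towards C4 or towards C11) is immaterial, since C9 returns to a carbonyl and C6 to a planar enol carbon in step 14. Regioselectivity (C7 on C6, C8 on C9) is required and is fixed by the polarity of the silyl enol ether and of the ketene. Chemoselectivity over the C1=CH2 alkene is also required and should follow from the far higher nucleophilicity of the enol ether under the triethylamine protocol, which is sluggish with unactivated alkenes, and from the use of only a small excess of 23.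

Step 14
Reactants: 24 dichlorocyclobutanone adduct of 22
Product: 26 1-methylidene-13,14-dinorlongipinane-7,9-dione (seven-membered ring closed; C6 is CH2), via silyloxycyclobutanone 25 (not isolated)
Conditions: Zn, AcOH, iPrOH–H2O, 0 °C to rt
Reagents that add atoms: none
Why: Reductive dechlorination of the α,α-dichloroketone by zinc followed by desilylation and retro-aldol fragmentation, in which cleavage of the ring-fusion bond C6–C9 is driven by release of cyclobutanone and bicyclo[2.1.1]hexane strain and gives the seven-membered 7,9-dione while erasing the two ring-fusion stereocentres of 24.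

Step 15
Reactants: 26 1-methylidene-13,14-dinorlongipinane-7,9-dione
Product: 28 1-methylidenelongipinane-7,9-dione, via monomethyl dione 27 (not isolated)
Conditions: LiN(iPr)2 (2.2 equiv), THF–DMPU, −78 to 0 °C; MeI (1 equiv); LiN(iPr)2 (1.2 equiv); MeI
Reagents that add atoms: iodomethane, CI
Why: Twofold γ-alkylation of the β-diketone dianion, in which the only acidic hydrogens left after formation of the C8 enolate are on C6 (C10 is quaternary) and the more basic C6 carbanion is methylated each time, installing the gem-dimethyl group.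

Step 16
Reactants: 28 1-methylidenelongipinane-7,9-dione
Product: 31 (7R,9R)-1-methylidenelongipinane-7,9-diol, via ketol 29 (not isolated), via ketol 30 (not isolated)
Conditions: (S)-2-methyl-CBS-oxazaborolidine, catecholborane, toluene, −40 °C; aqueous work-up
Reagents that add atoms: none
Why: Corey–Bakshi–Shibata reduction of both carbonyls under catalyst control, in which each ketone is flanked by a quaternary carbon (large) and the C8 methylene (small) so that the S catalyst should give R at C7 and at C9 (the anti diol), with catecholborane chosen because it should not hydroborate the exocyclic alkene.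

Step 17
Reactants: 31 (7R,9R)-1-methylidenelongipinane-7,9-diol
Product: 33 (7R,9R)-7,9-dihydroxylongipinan-1-one, via ozonide 32 (not isolated)
Conditions: O3, CH2Cl2, −78 °C; then Me2S, −78 °C to rt
Reagents that add atoms: ozone, [O-][O+]=O
Why: Ozonolysis of the 1,1-disubstituted alkene with reductive work-up unmasks the C1 ketone without affecting the diol or any stereocentre.

Step 18
Reactants: 33 (7R,9R)-7,9-dihydroxylongipinan-1-one; 34 angelic acid ((Z)-2-methylbut-2-enoic acid)
Product: 37 (3R,4S,5S,7R,9R,10R,11R)-7,9-bis[(Z)-2-methylbut-2-enoyloxy]longipinan-1-one (CNP0283599.1), via 7-monoangelate 35 (not isolated), via 9-monoangelate 36 (not isolated)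
Conditions: 34 (6 equiv), 2,4,6-trichlorobenzoyl chloride (6 equiv), Et3N, toluene, rt; then 33, 80 °C
Reagents that add atoms: angelic acid (second equivalent of 34), C/C=C(/C)C(O)=O
Why: Yamaguchi-type esterification through the preformed mixed anhydride of 34 and without a nucleophilic amine catalyst, in which each of the two hydroxyl groups takes up one angeloyl group (the first acylation gives the monoesters 35 and 36, the second converts both into 37, so two molecules of angelic acid are consumed per molecule of 33), conditions under which angelates should form on hindered secondary alcohols without Z-to-E isomerisation and with retention at both carbinols.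

**Compound list**

1 | (S)-4-benzyl-3-propanoyl-1,3-oxazolidin-2-one | CCC(=O)N1[C@@H](Cc2ccccc2)COC1=O | starting material
2 | ethyl (E)-4-bromo-3-methylbut-2-enoate | CCOC(=O)/C=C(\C)CBr | starting material
3 | ethyl (2E,5R)-6-[(4S)-4-benzyl-2-oxo-1,3-oxazolidin-3-yl]-3,5-dimethyl-6-oxohex-2-enoate | CCOC(=O)/C=C(\C)C[C@@H](C)C(=O)N1[C@@H](Cc2ccccc2)COC1=O | intermediate
4 | ethyl (2E,5R)-6-hydroxy-3,5-dimethylhex-2-enoate | CCOC(=O)/C=C(\C)C[C@@H](C)CO | intermediate
5 | ethyl (2E,5R)-3,5-dimethyl-6-oxohex-2-enoate | CCOC(=O)/C=C(\C)C[C@@H](C)C=O | intermediate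
6 | 2-(triphenylphosphoranylidene)propanal | CC(C=O)=P(c1ccccc1)(c1ccccc1)c1ccccc1 | starting material
7 | ethyl (2E,5R,6E)-3,5,7-trimethyl-8-oxoocta-2,6-dienoate | CCOC(=O)/C=C(\C)C[C@@H](C)/C=C(\C)C=O | intermediate
8 | ethyl (2E,5R,6E)-8-hydroxy-3,5,7-trimethylocta-2,6-dienoate | CCOC(=O)/C=C(\C)C[C@@H](C)/C=C(\C)CO | intermediate (not isolated)
9 | (2E,5R,6E)-8-hydroxy-3,5,7-trimethylocta-2,6-dienoic acid | OC(=O)/C=C(\C)C[C@@H](C)/C=C(\C)CO | intermediate
10 | acetic (2E,5R,6E)-8-acetoxy-3,5,7-trimethylocta-2,6-dienoic anhydride | CC(=O)OC(=O)/C=C(\C)C[C@@H](C)/C=C(\C)COC(C)=O | intermediate (not isolated)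
11 | (2E,5R,6E)-8-acetoxy-3,5,7-trimethylocta-2,6-dienoic acid | OC(=O)/C=C(\C)C[C@@H](C)/C=C(\C)COC(C)=O | intermediate
12 | (2E,5R,6E)-8-acetoxy-3,5,7-trimethylocta-2,6-dienoyl chloride | ClC(=O)/C=C(\C)C[C@@H](C)/C=C(\C)COC(C)=O | intermediate (not isolated)
13 | (5R,6E)-8-acetoxy-5,7-dimethyl-3-methylideneocta-1,6-dien-1-one (vinylketene) | O=C=CC(=C)C[C@@H](C)/C=C(\C)COC(C)=O | intermediate (not isolated)
14 | [(1S,4R,5R,7R)-4,7-dimethyl-2-methylidene-6-oxobicyclo[3.1.1]heptan-7-yl]methyl acetate (7-methyl syn to the C2–C4 bridge, 4-methyl on the C6 side) | CC(=O)OC[C@]1(C)[C@@H]2C(=O)[C@H]1C(=C)C[C@H]2C | intermediate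
15 | hydrazone of [(1S,4R,5R,7R)-4,7-dimethyl-2-methylidene-6-oxobicyclo[3.1.1]heptan-7-yl]methanol | OC[C@]1(C)[C@@H]2C(=NN)[C@H]1C(=C)C[C@H]2C | intermediate (not isolated)
16 | [(1S,4R,5R,7R)-4,7-dimethyl-2-methylidenebicyclo[3.1.1]heptan-7-yl]methanol | OC[C@]1(C)[C@@H]2C[C@H]1C(=C)C[C@H]2C | intermediate
17 | (1S,4R,5R,7R)-4,7-dimethyl-2-methylidenebicyclo[3.1.1]heptane-7-carbaldehyde | O=C[C@]1(C)[C@@H]2C[C@H]1C(=C)C[C@H]2C | intermediate (not isolated)
18 | (1S,4R,5R,7R)-4,7-dimethyl-2-methylidenebicyclo[3.1.1]heptane-7-carboxylic acid | OC(=O)[C@]1(C)[C@@H]2C[C@H]1C(=C)C[C@H]2C | intermediate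
19 | (1S,4R,5R,7R)-4,7-dimethyl-2-methylidenebicyclo[3.1.1]heptane-7-carbonyl chloride | ClC(=O)[C@]1(C)[C@@H]2C[C@H]1C(=C)C[C@H]2C | intermediate (not isolated)
20 | 2-diazo-1-[(1S,4R,5R,7R)-4,7-dimethyl-2-methylidenebicyclo[3.1.1]heptan-7-yl]ethan-1-one | [N-]=[N+]=CC(=O)[C@]1(C)[C@@H]2C[C@H]1C(=C)C[C@H]2C | intermediate
21 | 5,7-dimethyl-3-methylidenetricyclo[4.3.0.0(2,7)]nonan-8-one (C9 carbonyl bonded directly to C6H2; cyclobutane and C3 configured as in 37) | O=C1[C@]2(C)[C@@H]3[C@@H]([C@H]2C(=C)C[C@H]3C)C1 | intermediate
22 | trimethylsilyl enol ether of 21 (C9–OSiMe3, C9=C6) | C[Si](C)(C)OC1[C@]2(C)[C@@H]3[C@@H]([C@H]2C(=C)C[C@H]3C)C=1 | intermediate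
23 | dichloroacetyl chloride | ClC(Cl)C(Cl)=O | starting material
24 | dichlorocyclobutanone adduct of 22 (ring C6–C7(=O)–C8Cl2–C9(OSiMe3), cis-fused, both face isomers) | C[Si](C)(C)OC12[C@]3(C)[C@@H]4[C@@H]([C@H]3C(=C)C[C@H]4C)C1C(=O)C2(Cl)Cl | intermediate
25 | dechlorinated adduct (as 24 with C8H2) | C[Si](C)(C)OC12[C@]3(C)[C@@H]4[C@@H]([C@H]3C(=C)C[C@H]4C)C1C(=O)C2 | intermediate (not isolated)
26 | 1-methylidene-13,14-dinorlongipinane-7,9-dione | O=C1CC(=O)[C@]2(C)[C@@H]3[C@@H]([C@H]2C(=C)C[C@H]3C)C1 | intermediate
27 | 1-methylidene-13-norlongipinane-7,9-dione (C6 monomethyl, both epimers) | O=C1CC(=O)[C@]2(C)[C@@H]3[C@@H]([C@H]2C(=C)C[C@H]3C)C1C | intermediate (not isolated)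
28 | 1-methylidenelongipinane-7,9-dione | O=C1CC(=O)[C@]2(C)[C@@H]3[C@@H]([C@H]2C(=C)C[C@H]3C)C1(C)C | intermediate
29 | (7R)-7-hydroxy-1-methylidenelongipinan-9-one | O[C@@H]1CC(=O)[C@]2(C)[C@@H]3[C@@H]([C@H]2C(=C)C[C@H]3C)C1(C)C | intermediate (not isolated)
30 | (9R)-9-hydroxy-1-methylidenelongipinan-7-one | O=C1C[C@@H](O)[C@]2(C)[C@@H]3[C@@H]([C@H]2C(=C)C[C@H]3C)C1(C)C | intermediate (not isolated)
31 | (7R,9R)-1-methylidenelongipinane-7,9-diol | O[C@@H]1C[C@@H](O)[C@]2(C)[C@@H]3[C@@H]([C@H]2C(=C)C[C@H]3C)C1(C)C | intermediate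
32 | ozonide of 31 (spiro-1,2,4-trioxolane at C1) | O[C@@H]1C[C@@H](O)[C@]2(C)[C@@H]3[C@@H]([C@H]2C4(OOCO4)C[C@H]3C)C1(C)C | intermediate (not isolated)
33 | (7R,9R)-7,9-dihydroxylongipinan-1-one | O[C@@H]1C[C@@H](O)[C@]2(C)[C@@H]3[C@@H]([C@H]2C(=O)C[C@H]3C)C1(C)C | intermediate
34 | angelic acid, (Z)-2-methylbut-2-enoic acid | C/C=C(/C)C(O)=O | starting material
35 | (7R,9R)-7-angeloyloxy-9-hydroxylongipinan-1-one | C/C=C(/C)C(=O)O[C@@H]1C[C@@H](O)[C@]2(C)[C@@H]3[C@@H]([C@H]2C(=O)C[C@H]3C)C1(C)C | intermediate (not isolated)
36 | (7R,9R)-9-angeloyloxy-7-hydroxylongipinan-1-one | O[C@@H]1C[C@@H](OC(=O)/C(C)=C\C)[C@]2(C)[C@@H]3[C@@H]([C@H]2C(=O)C[C@H]3C)C1(C)C | intermediate (not isolated)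
37 | (3R,4S,5S,7R,9R,10R,11R)-7,9-bis[(Z)-2-methylbut-2-enoyloxy]longipinan-1-one, CNP0283599.1 | C/C=C(/C)C(=O)O[C@@H]1C[C@@H](OC(=O)/C(C)=C\C)[C@]2(C)[C@@H]3[C@@H]([C@H]2C(=O)C[C@H]3C)C1(C)C | target

**Step count and risks**

Total step count: 18. Longest linear sequence: 18 steps (from 1 and 2 to 37).

Steps most likely to fail:

Step 15. The second metalation at the hindered C6 methine may be incomplete, with proton transfer to the C8 enolate and O- or C8-methylation competing, so that the quaternary centre is not reached. The fallback sets out from dione 26. Condensation with pyrrolidine (TsOH cat., toluene, reflux, water removal) should take place at the less hindered C7 carbonyl and give the vinylogous amide 7-(pyrrolidin-1-yl)-1-methylidene-13,14-dinorlongipin-7-en-9-one F4. Its extended enolate (LiN(iPr)2, THF, −78 °C) can only form by removal of a C6 hydrogen, because C10 is quaternary, and γ-methylation with MeI should give the C6-monomethyl vinylogous amide F5 and, after a second deprotonation and methylation, the 6,6-dimethyl vinylogous amide F6. Mild acidic hydrolysis (aqueous AcOH–NaOAc, THF, 60 °C) should return the route to dione 28.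

Step 11. The acceptor carbenoid may be diverted (Wolff rearrangement, dimerisation, attack on the C1 alkene) before it inserts into the strong cyclobutane C–H bond. The fallback sets out from acid 18. Its chloride 19 (made as in step 10) is used to acylate LiCH2CO2Et (2 equiv, THF, −78 °C), which should give the β-keto ester ethyl 3-[(1S,4R,5R,7R)-4,7-dimethyl-2-methylidenebicyclo[3.1.1]heptan-7-yl]-3-oxopropanoate F1. Regitz diazo transfer (4-acetamidobenzenesulfonyl azide, Et3N, MeCN) should give the diazo keto ester F2. The resulting acceptor/acceptor carbenoid (Rh2(OAc)4, CH2Cl2, 40 °C), the class best suited to cyclopentanone-forming C–H insertion, should close the five-membered ring to the tricyclic β-keto ester F3, in which the ester serves as a temporary activating group. Krapcho dealkoxycarbonylation (LiCl, wet DMSO, 150 °C) should return the route to ketone 21.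

Step 16. Catalyst control may be lost through slow reduction of the doubly neopentyl β-diketone and enol borate formation, leading to stereorandom or incomplete reduction. The fallback sets out from dione 28 and replaces reagent control by substrate-directed reduction and separation. Partial reduction with NaBH4 (MeOH–CH2Cl2, −78 °C) should give the ketols 29 and 30 together with their epimers, the (7S)-ketol F7 and the (9S)-ketol F8. Hydroxyl-directed Evans–Saksena reduction (Me4NBH(OAc)3, AcOH–MeCN, −20 °C) should convert all four into two trans diols only, 31 and its (7S,9S) diastereomer F9. These two are diastereomers because the tricyclic core is homochiral, so they should be separable by chromatography. F9 is returned to 28 by Dess–Martin oxidation, and 31 rejoins the route.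

Further compounds
F1 | step 11 | ethyl 3-[(1S,4R,5R,7R)-4,7-dimethyl-2-methylidenebicyclo[3.1.1]heptan-7-yl]-3-oxopropanoate | CCOC(=O)CC(=O)[C@]1(C)[C@@H]2C[C@H]1C(=C)C[C@H]2C
F2 | step 11 | ethyl 2-diazo-3-[(1S,4R,5R,7R)-4,7-dimethyl-2-methylidenebicyclo[3.1.1]heptan-7-yl]-3-oxopropanoate | CCOC(=O)C(=[N+]=[N-])C(=O)[C@]1(C)[C@@H]2C[C@H]1C(=C)C[C@H]2C
F3 | step 11 | ethyl 5,7-dimethyl-3-methylidene-8-oxotricyclo[4.3.0.0(2,7)]nonane-9-carboxylate (21 with CO2Et on C6) | O=C1[C@]2(C)[C@@H]3[C@@H]([C@H]2C(=C)C[C@H]3C)C1C(=O)OCC
F4 | step 15 | 7-(pyrrolidin-1-yl)-1-methylidene-13,14-dinorlongipin-7-en-9-one | C1CCN(C1)C1=CC(=O)[C@]2(C)[C@@H]3[C@@H]([C@H]2C(=C)C[C@H]3C)C1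
F5 | step 15 | 7-(pyrrolidin-1-yl)-1-methylidene-13-norlongipin-7-en-9-one (C6 monomethyl, both epimers) | C1CCN(C1)C1=CC(=O)[C@]2(C)[C@@H]3[C@@H]([C@H]2C(=C)C[C@H]3C)C1C
F6 | step 15 | 7-(pyrrolidin-1-yl)-1-methylidenelongipin-7-en-9-one | C1CCN(C1)C1=CC(=O)[C@]2(C)[C@@H]3[C@@H]([C@H]2C(=C)C[C@H]3C)C1(C)C
F7 | step 16 | (7S)-7-hydroxy-1-methylidenelongipinan-9-one | O[C@H]1CC(=O)[C@]2(C)[C@@H]3[C@@H]([C@H]2C(=C)C[C@H]3C)C1(C)C
F8 | step 16 | (9S)-9-hydroxy-1-methylidenelongipinan-7-one | O=C1C[C@H](O)[C@]2(C)[C@@H]3[C@@H]([C@H]2C(=C)C[C@H]3C)C1(C)C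
F9 | step 16 | (7S,9S)-1-methylidenelongipinane-7,9-diol | O[C@H]1C[C@H](O)[C@]2(C)[C@@H]3[C@@H]([C@H]2C(=C)C[C@H]3C)C1(C)C
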